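Ring C is cut at O1–C2 and C4–C4a (flavanone numbering), which leaves a ring A phenol and an isoferuloyl unit. Both are first joined through a bond the target lacks, the aryl ester O1–C4, on a ring A that carries iodine at C4a. In one flask, iodine–lithium exchange triggers a 1,3 O-to-C acyl shift (C4–C4a) that releases O1 alone. After protonation, a cinchona thiourea closes ring C by enantioselective oxa-Michael addition (O1–C2, 2S). The step exploits the ortho pair O1/C4a of ring A: C8 is blocked by the prenyl group and O5 is masked, so acyl transfer and ring closure each have a single site.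

Key step: step 6

Assumption: the thiourea is taken to be whichever pseudo-enantiomer delivers the 2S product. The quinine- and quinidine-derived forms are both on sale, and a trial run decides between them, with nothing else changed.

Step 1
Reactants: 1 5-methoxyresorcinol (5-methoxybenzene-1,3-diol)
Product: 2 2-iodo-5-methoxybenzene-1,3-diol
Conditions: I2 (1.0 equiv), NaHCO3, H2O/THF, 0 °C to rt
Reagents that add atoms: iodine, II
Why: Electrophilic aromatic iodination of the phenolate should place iodine at C2 between the two hydroxyl groups, as in resorcinol itself, because that site is also para to the methoxy group while C4 and C6 are each crowded by OH and OMe.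

Step 2
Reactants: 2 2-iodo-5-methoxybenzene-1,3-diol
Product: 3 2-iodo-5-methoxy-4-(3-methylbut-2-en-1-yl)benzene-1,3-diol
Conditions: prenyl bromide (1.0 equiv), KOH (1.0 equiv), H2O, 0 °C to rt
Reagents that add atoms: prenyl bromide (1-bromo-3-methylbut-2-ene), CC(C)=CCBr
Why: This is C-alkylation of an ambident phloroglucinol-type phenolate, where water solvates the oxygen and so favours attack through carbon, and because iodine blocks C2 and the two free ring carbons are equivalent, only one C-monoprenyl isomer can form.

Step 3
Reactants: 3 2-iodo-5-methoxy-4-(3-methylbut-2-en-1-yl)benzene-1,3-diol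
Product: 4 2-iodo-5-methoxy-3-(methoxymethoxy)-6-(3-methylbut-2-en-1-yl)phenol
Conditions: MOMCl (1.0 equiv), i-Pr2NEt, CH2Cl2, 0 °C
Reagents that add atoms: chloromethyl methyl ether (MOMCl), COCCl
Why: In this phenol O-alkylation (MOM ether formation) the hydroxyl group flanked by I and H (the later O5) should react faster than the one wedged between I and the prenyl group (the later O1).

Step 4
Reactants: 5 isoferulic acid, (E)-3-(3-hydroxy-4-methoxyphenyl)prop-2-enoic acid
Product: 7 (E)-3-[4-methoxy-3-(methoxymethoxy)phenyl]prop-2-enoic acid, via methoxymethyl ester 6 (not isolated)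
Conditions: MOMCl (2.5 equiv), i-Pr2NEt, CH2Cl2, 0 °C to rt; then LiOH, THF/MeOH/H2O, rt; cold dilute HCl to pH 4
Reagents that add atoms: chloromethyl methyl ether (MOMCl), COCCl; lithium hydroxide, [Li+].[OH-]
Why: Exhaustive O-alkylation followed by saponification in the same flask works because the acyloxy acetal (MOM ester) is hydrolysed far faster than the aryl MOM ether.

Step 5
Reactants: 4 2-iodo-5-methoxy-3-(methoxymethoxy)-6-(3-methylbut-2-en-1-yl)phenol; 7 (E)-3-[4-methoxy-3-(methoxymethoxy)phenyl]prop-2-enoic acid
Product: 8 2-iodo-5-methoxy-3-(methoxymethoxy)-6-(3-methylbut-2-en-1-yl)phenyl (E)-3-[4-methoxy-3-(methoxymethoxy)phenyl]prop-2-enoate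
Conditions: DCC, 4-(dimethylamino)pyridine (0.2 equiv), CH2Cl2, 0 °C to rt
Reagents that add atoms: none
Why: In this Steglich esterification the acylpyridinium ion is reactive enough for the di-ortho-substituted phenol, and O1–H is the only free hydroxyl group in either partner.

Step 6
Reactants: 8 2-iodo-5-methoxy-3-(methoxymethoxy)-6-(3-methylbut-2-en-1-yl)phenyl (E)-3-[4-methoxy-3-(methoxymethoxy)phenyl]prop-2-enoate
Product: 12 (2S)-7-methoxy-5-(methoxymethoxy)-2-[4-methoxy-3-(methoxymethoxy)phenyl]-8-(3-methylbut-2-en-1-yl)chroman-4-one, via aryllithium 9 (not isolated), via lithium chalcone phenolate 10 (not isolated), via 2'-hydroxychalcone 11 (not isolated)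
Conditions: mesityllithium (1.1 equiv, made beforehand from 2-bromomesitylene and t-BuLi in THF at −78 °C), THF, −78 °C; AcOH (1.1 equiv), −78 to 0 °C; THF exchanged for toluene in the same flask; N-[3,5-bis(trifluoromethyl)phenyl]thiourea derived from 9-amino-9-deoxy-epi-quinine or 9-amino-9-deoxy-epi-quinidine (20 mol %; the pseudo-enantiomer that gives (2S)-12), 0 °C
Reagents that add atoms: none
Why: Mesityllithium, too hindered to add to the cinnamate, exchanges the iodine faster than it attacks anything else, and the C4a carbanion of 9 adds to the adjacent ester carbonyl through a four-membered transition state and expels O1, which forms C4–C4a and gives phenolate 10; the closest known reaction type is the anionic Fries rearrangement of ortho-haloaryl esters set off by halogen–metal exchange. Phenolate 10 cannot cyclise in the aprotic medium, because the flavanone enolate is far more basic than the chelated phenolate, so no racemic ring closure runs before the acid and the catalyst are in place. In 11 the thiourea binds the C4 carbonyl while the quinuclidine takes the O1 proton, and ring C closes by a 6-endo-trig oxa-Michael addition that forms O1–C2, the known organocatalytic counterpart of the chalcone isomerase reaction. The C2 stereocentre is set by the catalyst alone, which lets O1 reach one face of the E-enone; the 6'-alkoxy group twists the aryl ketone and pushes the equilibrium to the flavanone, as in the cyclisation of xanthohumol to isoxanthohumol, so that the retro-reaction that would racemise 12 should stay slow at 0 °C. Site selectivity rests on the substrate: iodine fixes the carbanion at C4a, the Z ester conformation keeps the β-carbon out of its reach, C8 is blocked by the prenyl group, and O5 stays a MOM ether, so that only the oxygen released from the ester can add. What else is in the flask (an aryl iodide and lithium salts that do not dissolve in toluene) is inert to the catalyst, which is why both bonds can be made in one flask.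

Step 7
Reactants: 12 (2S)-7-methoxy-5-(methoxymethoxy)-2-[4-methoxy-3-(methoxymethoxy)phenyl]-8-(3-methylbut-2-en-1-yl)chroman-4-one
Product: 13 (2S)-5-hydroxy-2-(3-hydroxy-4-methoxyphenyl)-7-methoxy-8-(3-methylbut-2-en-1-yl)chroman-4-one (target)
Conditions: conc. HCl (cat.), MeOH, rt to 40 °C
Reagents that add atoms: none
Why: Acid-catalysed acetal exchange removes both MOM groups, the prenyl group has no free ortho hydroxyl group with which to close a chroman, and the absence of base avoids the ring opening that would racemise C2 or move the prenyl group to C6.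

Compound list
1 | 5-methoxyresorcinol | COc1cc(O)cc(O)c1 | starting material
2 | 2-iodo-5-methoxybenzene-1,3-diol | COc1cc(O)c(I)c(O)c1 | intermediate
3 | 2-iodo-5-methoxy-4-(3-methylbut-2-en-1-yl)benzene-1,3-diol | COc1cc(O)c(I)c(O)c1CC=C(C)C | intermediate
4 | 2-iodo-5-methoxy-3-(methoxymethoxy)-6-(3-methylbut-2-en-1-yl)phenol | COCOc1cc(OC)c(CC=C(C)C)c(O)c1I | intermediate
5 | isoferulic acid, (E)-3-(3-hydroxy-4-methoxyphenyl)prop-2-enoic acid | COc1ccc(/C=C/C(=O)O)cc1O | starting material
6 | methoxymethyl (E)-3-[4-methoxy-3-(methoxymethoxy)phenyl]prop-2-enoate (not isolated) | COCOC(=O)/C=C/c1ccc(OC)c(OCOC)c1 | intermediate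
7 | (E)-3-[4-methoxy-3-(methoxymethoxy)phenyl]prop-2-enoic acid | COCOc1cc(/C=C/C(=O)O)ccc1OC | intermediate
8 | aryl cinnamate from 4 and 7 (ester O1–C4, iodine at C4a) | COCOc1cc(/C=C/C(=O)Oc2c(I)c(OCOC)cc(OC)c2CC=C(C)C)ccc1OC | intermediate
9 | aryllithium from 8, lithium at C4a (not isolated) | COCOc1cc(/C=C/C(=O)Oc2c([Li])c(OCOC)cc(OC)c2CC=C(C)C)ccc1OC | intermediate
10 | lithium 2'-phenolate of chalcone 11 (not isolated) | [Li+].[O-]c1c(CC=C(C)C)c(OC)cc(OCOC)c1C(=O)/C=C/c1ccc(OC)c(OCOC)c1 | intermediate
11 | (E)-1-[2-hydroxy-4-methoxy-6-(methoxymethoxy)-3-(3-methylbut-2-en-1-yl)phenyl]-3-[4-methoxy-3-(methoxymethoxy)phenyl]prop-2-en-1-one (not isolated) | Oc1c(CC=C(C)C)c(OC)cc(OCOC)c1C(=O)/C=C/c1ccc(OC)c(OCOC)c1 | intermediate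
12 | (2S)-7-methoxy-5-(methoxymethoxy)-2-[4-methoxy-3-(methoxymethoxy)phenyl]-8-(3-methylbut-2-en-1-yl)chroman-4-one | COc1ccc([C@@H]2CC(=O)c3c(OCOC)cc(OC)c(CC=C(C)C)c3O2)cc1OCOC | intermediate
13 | (2S)-5-hydroxy-2-(3-hydroxy-4-methoxyphenyl)-7-methoxy-8-(3-methylbut-2-en-1-yl)chroman-4-one | COc1ccc([C@@H]2CC(=O)c3c(O)cc(OC)c(CC=C(C)C)c3O2)cc1O | target

Total step count: 7
Longest linear sequence: 6 (steps 1, 2, 3, 5, 6, 7)

Steps most likely to fail

Step 6. The ring closure may be slow or reversible under the catalyst, which would erode the enantiomeric purity, and lithium salts may bind the thiourea and stall it. The fallback replaces asymmetric ring closure by resolution. It sets out from 11, which is isolated by aqueous work-up after the acyl shift. NaOAc in refluxing EtOH should cyclise it to the racemic bis-MOM flavanone F1. Kinetic resolution by asymmetric transfer hydrogenation with RuCl(p-cymene)[(R,R)-TsDPEN] in HCO2H/Et3N should reduce the 2R ketone, for which catalyst and substrate both favour the cis alcohol, to the cis-(2R,4R)-flavan-4-ol F2. The 2S ketone should be left behind and is separated by chromatography. The fallback comes back to the route at 12.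

Step 2. O-alkylation, double alkylation and attack at the iodine-bearing carbon may compete with the wanted C-prenylation. The fallback delivers the prenyl group by a sigmatropic shift and sets out from 2. Mono-etherification with 3-chloro-3-methylbut-1-yne (DBU, CuCl2 cat., MeCN, 0 °C) should give the 1,1-dimethylpropargyl ether F3. Semihydrogenation (H2, Pd/CaCO3 poisoned with Pb(OAc)2, quinoline, EtOAc) should give the 1,1-dimethylallyl ether F4. An aromatic Claisen rearrangement (toluene, 110 °C) then moves the allyl group, with inversion of its ends, to the only free ortho carbon. The fallback comes back to the route at 3.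

Step 3. Discrimination between the two hydroxyl groups may be poor, which would place the MOM group on O1 or on both oxygens. The fallback reverses the order of events and sets out from 2, whose two hydroxyl groups are equivalent. MOMCl (0.9 equiv) with i-Pr2NEt should give the mono-MOM ether F5, and the diol and the bis-ether are separated and recycled. The sodium phenolate of F5 (NaH, toluene) is then alkylated with prenyl bromide. The non-polar medium directs attack to the ortho carbon, and only one ortho carbon is free. The fallback comes back to the route at 4.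

Further compounds
F1 | step 6 | racemic 7-methoxy-5-(methoxymethoxy)-2-[4-methoxy-3-(methoxymethoxy)phenyl]-8-(3-methylbut-2-en-1-yl)chroman-4-one | COc1ccc(C2CC(=O)c3c(OCOC)cc(OC)c(CC=C(C)C)c3O2)cc1OCOC
F2 | step 6 | (2R,4R)-7-methoxy-5-(methoxymethoxy)-2-[4-methoxy-3-(methoxymethoxy)phenyl]-8-(3-methylbut-2-en-1-yl)chroman-4-ol | COc1ccc([C@H]2C[C@@H](O)c3c(OCOC)cc(OC)c(CC=C(C)C)c3O2)cc1OCOC
F3 | step 2 | 2-iodo-5-methoxy-3-[(2-methylbut-3-yn-2-yl)oxy]phenol | C#CC(C)(C)Oc1cc(OC)cc(O)c1I
F4 | step 2 | 2-iodo-5-methoxy-3-[(2-methylbut-3-en-2-yl)oxy]phenol | C=CC(C)(C)Oc1cc(OC)cc(O)c1I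
F5 | step 3 | 2-iodo-5-methoxy-3-(methoxymethoxy)phenol | COCOc1cc(OC)cc(O)c1I
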